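**Plan**

1. Numbering (chromene): O1, C2, C3, C4 (C=O), C4a, C5 (enol), C6, C7 (C=O), C8 (quaternary), C8a. Ring A is the carbocycle and ring B the pyranone.
2. Enabling feature: ring B is a 2,3-dihydropyran-4-one, O1–C8a=C4a–C4(=O)–C3–C2. This is the retron of an aldehyde plus a 1-alkoxy-3-silyloxy diene. Cutting O1–C8a and C2–C3 gives acetaldehyde and the diene C8a(OMe)=C4a–C4(OSiEt3)=C3H–CH3 held inside ring A.
3. Further cuts: the acid and C5-OH go back to a C5–O enol lactone. The lactone is cut at C6–CH(Ph) and O5–C(=O) (cinnamaldehyde). Ring A is cut at C6–C7 (Dieckmann), C4a–C4 (halo-aldol), C4a–C5 (acetylide acylation) and C8a≡C4a (aldehyde homologation). C8 goes back to a malonate.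
4. Forward order: quaternary malonate, alkynyl ester, C8a-methoxy enedione, ring A, lactone ring, ring B, lactone opening.
5. Stereochemistry: the lavandulyl centre comes from (R)-lavandulol, C8 from asymmetric phase-transfer prenylation, and the benzylic carbon from chiral carbene catalysis. C2 and C3 (cis) come from a chiral boron Lewis acid acting on the Z-enol silane.

Key step: step 14

Assumption: the facial sense of two chiral catalysts (steps 3, 14) is assigned by analogy with simpler substrates, and the antipode is used if the sense proves opposite. The enantiomer of the carbene that gives 19 is used in step 12. All three catalysts exist in both enantiomeric forms.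

Notation: Lav = (2S)-5-methyl-2-(prop-1-en-2-yl)hex-4-en-1-yl. This is the unchanged spatial arrangement of (R)-lavandulol; the CIP label changes once CH2–O/I becomes CH2–C. Prenyl = 3-methylbut-2-en-1-yl.

**Step 1**
Reactants: 1 (R)-lavandulol
Product: 2 (R)-lavandulyl iodide, (2R)-1-iodo-5-methyl-2-(prop-1-en-2-yl)hex-4-ene
Conditions: I2, PPh3, imidazole, CH2Cl2, 0 °C
Reagents that add atoms: iodine, II
Why: The Appel-type iodination displaces the activated primary oxygen by SN2 at CH2 under neutral conditions, so the neighbouring stereocentre and both alkenes are untouched.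

**Step 2**
Reactants: 2 (R)-lavandulyl iodide; 3 tert-butyl methyl malonate
Product: 4 1-tert-butyl 3-methyl 2-Lav-propanedioate (labile epimers at the malonate CH)
Conditions: NaH, 3 in excess, THF–DMF, 0 to 50 °C
Reagents that add atoms: none
Why: In this malonic ester alkylation the soft sodium enolate substitutes the primary iodide rather than eliminating, excess malonate suppresses dialkylation, and the labile new CH centre is erased in step 3.

**Step 3**
Reactants: 4 Lav-malonate; 5 prenyl bromide
Product: 6 1-tert-butyl 3-methyl (2R)-2-Lav-2-prenylpropanedioate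
Conditions: (S,S)-3,4,5-trifluorophenyl-NAS bromide (5 mol %), 50 % aq. KOH, toluene, −40 °C
Reagents that add atoms: none
Why: In this asymmetric phase-transfer alkylation of an α-monosubstituted tert-butyl/methyl malonate with an allylic bromide, the chiral spiro-ammonium ion pair tells the enolate faces apart through the size difference of the two esters and so sets C8, and any minor epimer is a diastereomer (lavandulyl centre) that chromatography should remove.

**Step 4**
Reactants: 6 quaternary malonate
Product: 8 (2S)-2-(methoxycarbonyl)-5-methyl-2-Lav-hex-4-enoic acid, via trimethylsilyl ester 7 (not isolated)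
Conditions: TMSOTf, 2,6-lutidine, CH2Cl2, 0 °C; then H2O
Reagents that add atoms: trimethylsilyl triflate (silyl group only in 7), C[Si](C)(C)OS(=O)(=O)C(F)(F)F
Why: Silyl-triflate-mediated tert-butyl ester cleavage (loss of isobutene) under lutidine buffering avoids the free strong acid that would lactonise the acid onto the prenyl alkene, and the methyl ester is inert.

**Step 5**
Reactants: 8 half-acid
Product: 10 methyl (2S)-2-formyl-5-methyl-2-Lav-hex-4-enoate, via acid chloride 9 (not isolated)
Conditions: 1-chloro-N,N,2-trimethylprop-1-en-1-amine, CH2Cl2, 0 °C; then LiAlH(OtBu)3, THF, −78 °C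
Reagents that add atoms: 1-chloro-N,N,2-trimethylprop-1-en-1-amine (chlorine only in 9), CC(C)=C(Cl)N(C)C
Why: Acid chloride formation with an α-chloroenamine is free of HCl, the hindered-hydride reduction of the acid chloride stops at the aldehyde, the methyl ester does not react at −78 °C, and quaternary C8 cannot epimerise.

**Step 6**
Reactants: 10 α-formyl ester
Product: 11 methyl (2S)-2-ethynyl-5-methyl-2-Lav-hex-4-enoate
Conditions: TMSCHN2, LDA, THF, −78 °C to rt; then H2O
Reagents that add atoms: trimethylsilyldiazomethane, C[Si](C)(C)C=[N+]=[N-]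
Why: The Colvin rearrangement (addition, Peterson-type loss of silanolate, N2 loss and 1,2-H shift of the alkylidene carbene) gives the terminal alkyne in an aprotic medium without methoxide, which could deformylate the non-enolisable α-formyl ester.

**Step 7**
Reactants: 11 alkynyl ester
Product: 12 methyl (2S)-5-methyl-2-Lav-2-(3-oxobut-1-yn-1-yl)hex-4-enoate
Conditions: LDA, THF, −78 °C; N-methoxy-N-methylacetamide, −78 to 0 °C; then AcOH
Reagents that add atoms: N-methoxy-N-methylacetamide, CC(=O)N(C)OC
Why: In this acylation of a lithium acetylide with an N-methoxy-N-methylamide, the chelated tetrahedral adduct prevents over-addition, 11 has no enolisable C–H, and the neopentyl ester is too hindered to compete.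

**Step 8**
Reactants: 12 methyl ynone; 13 propanal
Product: 14 methyl (2R)-2-[(1E)-2-acetyl-3-hydroxy-1-iodopent-1-en-1-yl]-5-methyl-2-Lav-hex-4-enoate (both carbinol epimers)
Conditions: MgI2, 13, CH2Cl2, 0 °C; then H2O
Reagents that add atoms: magnesium iodide, [Mg+2].[I-].[I-]
Why: In this three-component halo-aldol (iodide-initiated Morita–Baylis–Hillman-type) reaction, iodide adds to C8a of the Mg-activated ynone and the allenolate attacks propanal through C4a from the side of iodine, away from bulky C8, which forms C4a–C4 and leaves the acetyl group cis to C8.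

**Step 9**
Reactants: 14 iodo carbinol
Product: 15 methyl (2R)-2-[(1Z)-2-acetyl-1-iodo-3-oxopent-1-en-1-yl]-5-methyl-2-Lav-hex-4-enoate
Conditions: Dess–Martin periodinane, CH2Cl2, 0 °C to rt
Reagents that add atoms: none
Why: The Dess–Martin oxidation of the secondary allylic alcohol is neutral, spares the alkenes and the vinyl iodide, and merges both carbinol epimers into one ketone.

**Step 10**
Reactants: 15 iodo enedione
Product: 16 methyl (2S)-2-[(1Z)-2-acetyl-1-methoxy-3-oxopent-1-en-1-yl]-5-methyl-2-Lav-hex-4-enoate
Conditions: NaOMe (1.05 equiv), MeOH–THF, −20 °C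
Reagents that add atoms: sodium methoxide, [Na+].[O-]C
Why: Addition–elimination (vinylogous nucleophilic substitution) on the doubly activated β-iodo enedione puts the methoxy group on C8a, the former alkyne carbon next to C8, so no regiochemically ambiguous O-alkylation of a triketone is ever needed.

**Step 11**
Reactants: 16 methoxy enedione ester
Product: 17 (6S)-3-hydroxy-5-methoxy-6-Lav-6-prenyl-4-propanoylcyclohexa-2,4-dien-1-one (ring A: C8a-OMe, C4a-propanoyl, C5 enol, C6-H, C7 ketone)
Conditions: LiHMDS (2.3 equiv), THF, −78 to 0 °C; then cold 1 M HCl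
Reagents that add atoms: none
Why: In this Dieckmann condensation (6-exo-trig) the acetyl CH3 is deprotonated faster than the propanoyl CH2, lies cis to C8, is the smaller nucleophile toward the neopentyl ester and gives the more acidic C6-unsubstituted 1,3-dione whose enolate drives ring closure, while C8 keeps its configuration because C8a stays an enol ether as C7 becomes a ketone.

**Step 12**
Reactants: 17 ring A dione; 18 (E)-cinnamaldehyde
Product: 19 (4S,6S)-7-methoxy-6-Lav-6-prenyl-4-phenyl-8-propanoyl-3,4-dihydro-2H-chromene-2,5(6H)-dione (lactone O on C5, CHPh on C6, C7 ketone, C8a-OMe, C4a-propanoyl)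
Conditions: N-mesityl cis-aminoindanol-derived triazolium tetrafluoroborate (10 mol %, enantiomer giving the (S) benzylic centre), DBU (20 mol %), 3,3',5,5'-tetra-tert-butyldiphenoquinone (1.2 equiv), toluene, rt
Reagents that add atoms: none
Why: In this oxidative N-heterocyclic carbene catalysis (Michael addition–lactonisation of a cyclic 1,3-dione with an α,β-unsaturated acyl azolium), C6, the only soft carbon nucleophile of 17, adds to the β-carbon on the face left open by the chiral carbene and so sets the benzylic centre under catalyst control, and the acyl azolium is then captured by the C5 enol oxygen rather than by O7, which is screened by the two chains on C8.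

**Step 13**
Reactants: 19 lactone ketone
Product: 20 (4S,6S)-7-methoxy-6-Lav-6-prenyl-4-phenyl-8-[(1Z)-1-(triethylsilyloxy)prop-1-en-1-yl]-3,4-dihydro-2H-chromene-2,5(6H)-dione (ring-embedded diene)
Conditions: TESOTf (1.1 equiv), iPr2NEt, CH2Cl2, −78 to 0 °C
Reagents that add atoms: triethylsilyl triflate, CC[Si](CC)(CC)OS(=O)(=O)C(F)(F)F
Why: In this soft enolisation with a silyl triflate and a non-nucleophilic amine, C4 is the only ketone with α-hydrogens, allylic strain against fully substituted C4a places the methyl group cis to oxygen (Z), and one equivalent of reagent leaves the less basic lactone carbonyl alone.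

**Step 14**
Reactants: 20 ring-embedded diene; 21 acetaldehyde
Product: 23 C5–O enol lactone of the target (ring B = (2R,3S)-cis-2,3-dimethyl-2,3-dihydropyran-4-one fused to ring A at C4a–C8a; C8 S, benzylic S), via triethylsilyl aldol ether 22 (not isolated)
Conditions: 21 (5 equiv), chiral (acyloxy)borane from (2S,3S)-2-O-(2,6-diisopropoxybenzoyl)tartaric acid and 2-MeOC6H4B(OH)2 (20 mol %), EtCN, −78 °C; then HF·pyridine, THF, 0 °C
Reagents that add atoms: none
Why: Proposed new method: this is a formal hetero-Diels–Alder reaction in which the boron Lewis acid binds 21 and the C3 terminus of the Z-enol silane attacks its Si face, giving a cation delocalised between C4(OSiEt3) and C8a(OMe); silyl transfer gives 22, and on HF treatment the C2 oxygen adds to C8a and methanol leaves, so C2–C3 and O1–C8a are both made in one flask. The closest known reaction type is the chiral (acyloxy)borane-catalysed hetero-Diels–Alder or Mukaiyama aldol–cyclisation of acyclic 1-methoxy-3-silyloxy-1,3-pentadienes with aldehydes, which is cis-selective; what is new is a diene whose C8a=C4a bond lies inside a cyclohexadienone, which forces the methoxy group into the inside (Z) position and makes the stepwise path more likely than a concerted [4+2]. Ring B closes by a 6-endo-trig addition–elimination, the equivalent of the second σ-bond of the cycloaddition. C2 is set by the catalyst, which shields the Re face of the aldehyde, and C3 by the syn-selective extended transition state of the enol silane (a syn aldol maps onto the cis-2,3-dimethyl ring), while the remote C8 and benzylic centres should not interfere. The step needs O1 to end on C8a and not on C5, which is secured because C8a is the methoxy-stabilised cationic terminus of the diene whereas C5 is held as a non-donating enol-ester carbon in the lactone. No base is present at any stage, so the epimerisable C3 is not at risk.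

**Step 15**
Reactants: 23 enol lactone
Product: 24 target, (3S)-3-[(2R,3S,8S)-5-hydroxy-2,3-dimethyl-8-Lav-8-prenyl-4,7-dioxo-3,4,7,8-tetrahydro-2H-chromen-6-yl]-3-phenylpropanoic acid
Conditions: LiOH (2.2 equiv), THF–H2O, 0 °C, short contact; then cold 1 M HCl to pH 3
Reagents that add atoms: lithium hydroxide, [Li+].[OH-]
Why: In this saponification of an enol ester, hydroxide attacks the activated lactone carbonyl much faster than any other site, and the resulting carboxylate/C5-enolate dianion is too electron-rich for deprotonation at C3 or retro-oxa-Michael opening at 0 °C, so the cis-dimethyl unit should survive.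

**Compound list**

1 | (R)-lavandulol | C=C(C)[C@@H](CC=C(C)C)CO | starting material
2 | (R)-lavandulyl iodide | C=C(C)[C@@H](CC=C(C)C)CI | intermediate
3 | tert-butyl methyl malonate | COC(=O)CC(=O)OC(C)(C)C | starting material
4 | 1-tert-butyl 3-methyl 2-Lav-propanedioate | C=C(C)[C@@H](CC=C(C)C)CC(C(=O)OC)C(=O)OC(C)(C)C | intermediate
5 | prenyl bromide | CC(C)=CCBr | starting material
6 | 1-tert-butyl 3-methyl (2R)-2-Lav-2-prenylpropanedioate | C=C(C)[C@@H](CC=C(C)C)C[C@](CC=C(C)C)(C(=O)OC)C(=O)OC(C)(C)C | intermediate
7 | methyl trimethylsilyl (2R)-2-Lav-2-prenylpropanedioate | C=C(C)[C@@H](CC=C(C)C)C[C@](CC=C(C)C)(C(=O)OC)C(=O)O[Si](C)(C)C | intermediate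
8 | (2S)-2-(methoxycarbonyl)-5-methyl-2-Lav-hex-4-enoic acid | C=C(C)[C@@H](CC=C(C)C)C[C@](CC=C(C)C)(C(=O)OC)C(=O)O | intermediate
9 | methyl (2R)-2-(chlorocarbonyl)-5-methyl-2-Lav-hex-4-enoate | C=C(C)[C@@H](CC=C(C)C)C[C@](CC=C(C)C)(C(=O)OC)C(=O)Cl | intermediate
10 | methyl (2S)-2-formyl-5-methyl-2-Lav-hex-4-enoate | C=C(C)[C@@H](CC=C(C)C)C[C@](CC=C(C)C)(C(=O)OC)C=O | intermediate
11 | methyl (2S)-2-ethynyl-5-methyl-2-Lav-hex-4-enoate | C=C(C)[C@@H](CC=C(C)C)C[C@](CC=C(C)C)(C(=O)OC)C#C | intermediate
12 | methyl (2S)-5-methyl-2-Lav-2-(3-oxobut-1-yn-1-yl)hex-4-enoate | C=C(C)[C@@H](CC=C(C)C)C[C@](CC=C(C)C)(C(=O)OC)C#CC(C)=O | intermediate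
13 | propanal | CCC=O | starting material
14 | (E)-β-iodo carbinol (C8a-I, C4a-acetyl, C4-OH, both C4 epimers) | C=C(C)[C@@H](CC=C(C)C)C[C@](CC=C(C)C)(C(=O)OC)/C(I)=C(\C(C)=O)C(O)CC | intermediate
15 | (Z)-β-iodo enedione | C=C(C)[C@@H](CC=C(C)C)C[C@](CC=C(C)C)(C(=O)OC)/C(I)=C(\C(C)=O)C(=O)CC | intermediate
16 | (Z)-β-methoxy enedione | C=C(C)[C@@H](CC=C(C)C)C[C@](CC=C(C)C)(C(=O)OC)/C(OC)=C(\C(C)=O)C(=O)CC | intermediate
17 | (6S)-3-hydroxy-5-methoxy-6-Lav-6-prenyl-4-propanoylcyclohexa-2,4-dien-1-one | C=C(C)[C@@H](CC=C(C)C)C[C@]1(CC=C(C)C)C(=O)C=C(O)C(C(=O)CC)=C1OC | intermediate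
18 | (E)-cinnamaldehyde | O=C/C=C/c1ccccc1 | starting material
19 | lactone-locked ring A with C8a-OMe and C4a-propanoyl | C=C(C)[C@@H](CC=C(C)C)C[C@]1(CC=C(C)C)C(=O)C2=C(OC(=O)C[C@H]2c3ccccc3)C(C(=O)CC)=C1OC | intermediate
20 | Z-triethylsilyl enol ether of 19 (key-step precursor) | C=C(C)[C@@H](CC=C(C)C)C[C@]1(CC=C(C)C)C(=O)C2=C(OC(=O)C[C@H]2c3ccccc3)C(/C(O[Si](CC)(CC)CC)=C/C)=C1OC | intermediate
21 | acetaldehyde | CC=O | starting material
22 | syn aldol triethylsilyl ether (C2-OSiEt3, C8a-OMe still in place) | C=C(C)[C@@H](CC=C(C)C)C[C@]1(CC=C(C)C)C(=O)C2=C(OC(=O)C[C@H]2c3ccccc3)C(C(=O)[C@@H](C)[C@@H](C)O[Si](CC)(CC)CC)=C1OC | intermediate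
23 | C5–O enol lactone of the target (key-step product) | C=C(C)[C@@H](CC=C(C)C)C[C@]1(CC=C(C)C)C(=O)C2=C(OC(=O)C[C@H]2c3ccccc3)C4=C1O[C@H](C)[C@H](C)C4=O | intermediate
24 | CNP0150579.2 | C=C(C)[C@@H](CC=C(C)C)C[C@]1(CC=C(C)C)C(=O)C([C@@H](CC(=O)O)c2ccccc2)=C(O)C2=C1O[C@H](C)[C@H](C)C2=O | target

**Totals**

Total step count: 15. Longest linear sequence: 15 steps, from (R)-lavandulol (1) to 24.

**Steps most likely to fail**

Step 14. Several processes may go wrong:
- C–C bond formation may be slow at the crowded, cross-conjugated enol silane.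
- Syn selectivity may erode in the open transition state.
- The C2 oxygen may close onto C5 with expulsion of the lactone carboxylate.
- The prenyl or lavandulyl alkenes may cyclise under acid during desilylation.

The fallback uses known chemistry, sets out from ketone 19 and makes the two bonds in separate operations. Enolisation of 19 with the matched enantiomer of diisopinocampheylboron triflate and iPr2NEt in CH2Cl2 at −78 °C gives the Z-boron enolate. This adds to acetaldehyde 21 through a closed chair transition state, and a non-oxidative work-up with diethanolamine gives the syn β-hydroxy ketone F1. PPTS in CH2Cl2 at room temperature then exchanges the C8a methoxy group for the C2 hydroxyl by vinylogous transesterification. The route is rejoined at 23.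

Step 8. Iodide addition to the alkyne carbon next to quaternary C8 may be slow. The magnesium allenolate may be protonated before it meets the aldehyde. The two enolisable carbonyl partners may self-condense.

The fallback sets out from ynone 12 and makes C4a nucleophilic as an enaminone instead of an allenolate. Conjugate addition of dimethylamine in THF gives the (E)-enaminone F2. C-acylation at C4a with propanoyl chloride and Et3N gives the 2-acyl enaminone F3. Acid-mediated exchange with methanol (one equivalent of TsOH, MeOH) replaces the amine by methoxy. The route is rejoined at 16.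

Step 11. Enolisation may compete at the propanoyl CH2, with ring closure through C3. Liberated methoxide may deacylate the enedione. The two acyl groups may scramble about the push–pull double bond.

The fallback sets out from carbinol 14 and keeps C4 at the alcohol level, so that the acetyl group is the only enolisable ketone.
- Silylation with TESCl and imidazole gives the silyl ether F4.
- NaOMe converts it into the β-methoxy enone F5.
- LiHMDS closes ring A to the silyl-protected dione F6.
- Buffered HF·pyridine frees the ring carbinol F7.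
- MnO2 oxidises the allylic alcohol, and the route is rejoined at 17.

**Further compounds**

F1 | step 14 | syn β-hydroxy ketone (free C2-OH, C8a-OMe in place) | C=C(C)[C@@H](CC=C(C)C)C[C@]1(CC=C(C)C)C(=O)C2=C(OC(=O)C[C@H]2c3ccccc3)C(C(=O)[C@@H](C)[C@@H](C)O)=C1OC
F2 | step 8 | (E)-enaminone, dimethylamine adduct of 12 | C=C(C)[C@@H](CC=C(C)C)C[C@](CC=C(C)C)(C(=O)OC)/C(N(C)C)=C\C(C)=O
F3 | step 8 | 2-acyl enaminone (C8a-NMe2, C4a-acetyl and C4a-propanoyl) | C=C(C)[C@@H](CC=C(C)C)C[C@](CC=C(C)C)(C(=O)OC)/C(N(C)C)=C(\C(C)=O)C(=O)CC
F4 | step 11 | triethylsilyl ether of 14 | C=C(C)[C@@H](CC=C(C)C)C[C@](CC=C(C)C)(C(=O)OC)/C(I)=C(\C(C)=O)C(CC)O[Si](CC)(CC)CC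
F5 | step 11 | β-methoxy enone with C4-OSiEt3 | C=C(C)[C@@H](CC=C(C)C)C[C@](CC=C(C)C)(C(=O)OC)/C(OC)=C(\C(C)=O)C(CC)O[Si](CC)(CC)CC
F6 | step 11 | ring A dione with C4a-CH(OSiEt3)Et | C=C(C)[C@@H](CC=C(C)C)C[C@]1(CC=C(C)C)C(=O)C=C(O)C(C(CC)O[Si](CC)(CC)CC)=C1OC
F7 | step 11 | ring A dione with C4a-CH(OH)Et | C=C(C)[C@@H](CC=C(C)C)C[C@]1(CC=C(C)C)C(=O)C=C(O)C(C(O)CC)=C1OC
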